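The cyclopentane ring of each amino alcohol half is read as a 2-methylcyclopentanone (ring C4a–C5–C6–C7–C7a; C6 carbonyl between C5H2 and C7HMe) fused through C4a–C7a to the piperidine; the halves are joined at the end to (2E,6E)-2,6-dimethylocta-2,6-dienedioic acid by a double Mitsunobu esterification. Such a cyclopentanone is the hydroacylation product of a 4-pentenal, and that aldehyde is the Claisen product of an allyl propenyl ether. One operation on the propenyl ether of a 4-(hydroxymethyl)-1,2-dihydropyridine therefore makes C7–C7a by a [3,3] shift and C5–C6 by rhodium-catalysed hydroacylation, the chiral catalyst selecting one aldehyde enantiomer; the ether oxygen ends on C6.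

Key step: step 3

Numbering: atoms are numbered as in cyclopenta[c]pyridine (C1, N2, C3, C4, C4a, C5, C6, C7, C7a) unless pyridine numbering is named.
Assumption: (R)-BINAP is taken as the ligand enantiomer matched with the aldehyde that has the target configuration at C7a; if the sense of induction is the reverse, (S)-BINAP is used and nothing else changes.

Step 1
Reactants: 1 (3-methylpyridin-4-yl)methanol; 2 (E)-prop-1-enylboronic acid pinacol ester
Product: 3 3-methyl-4-{[(1E)-prop-1-en-1-yloxy]methyl}pyridine
Conditions: 2 (2.5 equiv), Cu(OAc)2 (2 equiv), Et3N (4 equiv), 4 Å MS, CH2Cl2, air, 25 °C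
Reagents that add atoms: none
Why: Copper-promoted oxidative C–O coupling of an alcohol with an alkenyl pinacol boronate (Chan–Lam type) should give the propenyl ether directly with retention of alkene geometry; no stereocentre is formed and the geometry is of no consequence later because C7 is equilibrated in step 3.

Step 2
Reactants: 3 3-methyl-4-{[(1E)-prop-1-en-1-yloxy]methyl}pyridine
Product: 4 methyl 5-methyl-4-{[(1E)-prop-1-en-1-yloxy]methyl}pyridine-1(2H)-carboxylate
Conditions: NaBH4, MeOH, −78 °C, ClCO2Me added slowly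
Reagents that add atoms: methyl chloroformate, COC(=O)Cl
Why: Fowler reduction: the pyridine is acylated on nitrogen and the N-methoxycarbonylpyridinium ion should take up hydride at C6 (pyridine numbering of 3), the α-carbon remote from the methyl group (C4 is blocked), to give the 1,2-dihydropyridine whose ring alkene, CH2O group and enol ether make up the allyl vinyl ether for step 3; the regioisomer from attack at C2 is removed by chromatography.

Step 3
Reactants: 4 methyl 5-methyl-4-{[(1E)-prop-1-en-1-yloxy]methyl}pyridine-1(2H)-carboxylate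
Product: 6 methyl (4aS,7R,7aS)-4,7-dimethyl-6-oxo-1,4a,5,6,7,7a-hexahydro-2H-cyclopenta[c]pyridine-2-carboxylate, via aldehyde 5 (not isolated)
Conditions: ClCH2CH2Cl, 120 °C, sealed tube; then [Rh((R)-BINAP)]ClO4 (5 mol %), 25 °C; then DBU (0.1 equiv), 25 °C
Reagents that add atoms: none
Why: Heating drives the [3,3] sigmatropic (Claisen) shift of the allyl propenyl ether through a chair transition state, which joins C7 to C7a, moves the ring alkene to the exocyclic C4a=C5 position and unmasks the C6 aldehyde (5); the cationic rhodium–diphosphine catalyst then inserts into the aldehyde C–H bond, delivers hydride to C4a and closes C5–C6 by reductive elimination. The closest known reactions are the tandem Claisen rearrangement–intramolecular hydroacylation of allyl vinyl ethers to cyclopentanones and the hydroacylation of racemic 3,4-disubstituted 4-pentenals by chiral cationic rhodium–BINAP complexes. The cyclopentanone closes from a six-membered acyl-rhodacycle, a net anti-Markovnikov (5-endo) addition of the acyl–H bond across the 1,1-disubstituted alkene. C7a is formed in the Claisen step without facial bias; C4a is fixed by catalyst-controlled hydride delivery, so the aldehyde enantiomer with the target configuration at C7a should give the cis-fused ketone 6 and its antipode a trans-fused diastereomer that is removed by chromatography (at most half of the material can reach 6); C7 is epimerisable and DBU sets it to the more stable configuration with the methyl group trans to C1. The step needs hydride transfer to C4a and not to C5 (which would give an allyl-rhodium through the dienyl carbamate); the unhindered primary alkyl–rhodium bond at C5 and the easy closure of the five-membered ring should secure this, and the ene-carbamate C3=C4 bond is left untouched.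

Step 4
Reactants: 6 methyl (4aS,7R,7aS)-4,7-dimethyl-6-oxo-1,4a,5,6,7,7a-hexahydro-2H-cyclopenta[c]pyridine-2-carboxylate
Product: 7 methyl (4S,4aR,7R,7aS)-4,7-dimethyl-6-oxooctahydro-2H-cyclopenta[c]pyridine-2-carboxylate
Conditions: H2 (3 atm), 10% Pd/C, EtOAc, 25 °C
Reagents that add atoms: none
Why: Heterogeneous hydrogenation of the ene-carbamate from the convex face of the cis-fused bicycle (the face that carries H4a and H7a) should place H4 cis to H4a and so set C4 as (S); the ketone is not reduced under these conditions.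

Step 5
Reactants: 7 methyl (4S,4aR,7R,7aS)-4,7-dimethyl-6-oxooctahydro-2H-cyclopenta[c]pyridine-2-carboxylate
Product: 8 (4S,4aR,6R,7R,7aS)-2,4,7-trimethyloctahydro-1H-cyclopenta[c]pyridin-6-ol (6-epi-incarvilline)
Conditions: LiAlH4 (4 equiv), THF, −78 °C to reflux; aqueous NaOH work-up
Reagents that add atoms: none
Why: LiAlH4 should first reduce the ketone by hydride attack on the convex face (anti to the piperidine ring, giving the trans-2-methylcyclopentanol relationship), which sets C6 as (R), and on heating reduce the methyl carbamate to the N-methyl group (carbamate reduction).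

Step 6
Reactants: 9 geranyl acetate, (2E)-3,7-dimethylocta-2,6-dien-1-yl acetate
Product: 10 (2E,6E)-8-hydroxy-3,7-dimethylocta-2,6-dien-1-yl acetate
Conditions: SeO2 (0.1 equiv), t-BuOOH (3 equiv), salicylic acid (0.1 equiv), CH2Cl2, 25 °C
Reagents that add atoms: tert-butyl hydroperoxide, CC(C)(C)OO
Why: Selenium dioxide allylic oxidation (ene reaction then [2,3] shift, Riley type) with tert-butyl hydroperoxide as terminal oxidant is selective for the (E)-methyl group of the terminal trisubstituted alkene, the other alkene being deactivated by the allylic acetate; both alkene geometries are kept.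

Step 7
Reactants: 10 (2E,6E)-8-hydroxy-3,7-dimethylocta-2,6-dien-1-yl acetate
Product: 11 (2E,6E)-2,6-dimethylocta-2,6-diene-1,8-diol
Conditions: K2CO3, MeOH, 25 °C
Reagents that add atoms: none
Why: Base-catalysed transesterification with methanol removes the acetate without touching the alkenes.

Step 8
Reactants: 11 (2E,6E)-2,6-dimethylocta-2,6-diene-1,8-diol
Product: 13 (2E,6E)-2,6-dimethylocta-2,6-dienedioic acid, via dialdehyde 12 (not isolated)
Conditions: TEMPO (0.2 equiv), PhI(OAc)2 (2.4 equiv), CH2Cl2, 25 °C; then NaClO2, NaH2PO4, 2-methyl-2-butene, t-BuOH/H2O, 25 °C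
Reagents that add atoms: sodium chlorite, [Na+].[O-]Cl=O
Why: Oxoammonium (TEMPO/PhI(OAc)2) oxidation should take both allylic alcohols to the dialdehyde without E/Z isomerisation, and Pinnick oxidation in the same flask converts both enals into carboxylic acids.

Step 9
Reactants: 8 (4S,4aR,6R,7R,7aS)-2,4,7-trimethyloctahydro-1H-cyclopenta[c]pyridin-6-ol (2.2 equiv); 13 (2E,6E)-2,6-dimethylocta-2,6-dienedioic acid
Product: 14 bis[(4S,4aR,6S,7R,7aS)-2,4,7-trimethyloctahydro-1H-cyclopenta[c]pyridin-6-yl] (2E,6E)-2,6-dimethylocta-2,6-dienedioate (CNP0240822.2)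
Conditions: PPh3 (2.8 equiv), DIAD (2.8 equiv), THF, 0 to 25 °C
Reagents that add atoms: none
Why: Double Mitsunobu esterification: each alkoxyphosphonium ion derived from 8 is displaced by a carboxylate of 13 with inversion (SN2), which converts (6R) into the (6S) configuration of the target at both ends; the tertiary amine is tolerated.

Compound list
1 | (3-methylpyridin-4-yl)methanol | Cc1cnccc1CO | starting material
2 | (E)-prop-1-enylboronic acid pinacol ester | C/C=C/B1OC(C)(C)C(C)(C)O1 | starting material
3 | 3-methyl-4-{[(1E)-prop-1-en-1-yloxy]methyl}pyridine | Cc1cnccc1CO/C=C/C | intermediate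
4 | methyl 5-methyl-4-{[(1E)-prop-1-en-1-yloxy]methyl}pyridine-1(2H)-carboxylate | COC(=O)N1CC=C(CO/C=C/C)C(C)=C1 | intermediate
5 | methyl 5-methyl-4-methylidene-3-(1-oxopropan-2-yl)-3,4-dihydropyridine-1(2H)-carboxylate (racemic at C3; the 3R enantiomer that goes on is drawn; side-chain centre unassigned) | COC(=O)N1C[C@H](C(C)C=O)C(=C)C(C)=C1 | intermediate
6 | methyl (4aS,7R,7aS)-4,7-dimethyl-6-oxo-1,4a,5,6,7,7a-hexahydro-2H-cyclopenta[c]pyridine-2-carboxylate | O=C1C[C@H]2[C@H](CN(C(=O)OC)C=C2C)[C@H]1C | intermediate
7 | methyl (4S,4aR,7R,7aS)-4,7-dimethyl-6-oxooctahydro-2H-cyclopenta[c]pyridine-2-carboxylate | O=C1C[C@H]2[C@H](CN(C(=O)OC)C[C@H]2C)[C@H]1C | intermediate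
8 | (4S,4aR,6R,7R,7aS)-2,4,7-trimethyloctahydro-1H-cyclopenta[c]pyridin-6-ol (6-epi-incarvilline) | O[C@@H]1C[C@H]2[C@H](CN(C)C[C@H]2C)[C@H]1C | intermediate
9 | geranyl acetate | CC(C)=CCC/C(C)=C/COC(C)=O | starting material
10 | (2E,6E)-8-hydroxy-3,7-dimethylocta-2,6-dien-1-yl acetate | OC/C(C)=C/CC/C(C)=C/COC(C)=O | intermediate
11 | (2E,6E)-2,6-dimethylocta-2,6-diene-1,8-diol | OC/C(C)=C/CC/C(C)=C/CO | intermediate
12 | (2E,6E)-2,6-dimethylocta-2,6-dienedial | O=C/C(C)=C/CC/C(C)=C/C=O | intermediate
13 | (2E,6E)-2,6-dimethylocta-2,6-dienedioic acid | OC(=O)/C(C)=C/CC/C(C)=C/C(=O)O | intermediate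
14 | bis[(4S,4aR,6S,7R,7aS)-2,4,7-trimethyloctahydro-1H-cyclopenta[c]pyridin-6-yl] (2E,6E)-2,6-dimethylocta-2,6-dienedioate | C/C(=C\C(=O)O[C@H]1C[C@H]2[C@H](CN(C)C[C@H]2C)[C@H]1C)CC/C=C(\C)C(=O)O[C@H]1C[C@H]2[C@H](CN(C)C[C@H]2C)[C@H]1C | target

Total step count: 9. Longest linear sequence: 6 steps (steps 1, 2, 3, 4, 5, 9).

Steps most likely to fail

Step 3. The chiral catalyst may discriminate poorly between the two enantiomers of aldehyde 5, so that the cis-fused ketone forms with low enantiomeric purity. The fallback sets out from 3 and obtains the absolute configuration from a covalent auxiliary instead of from the catalyst. The acylpyridinium reduction is run with (1R,2S,5R)-menthyl chloroformate and NaBH4 to give (1R,2S,5R)-menthyl 5-methyl-4-{[(1E)-prop-1-en-1-yloxy]methyl}pyridine-1(2H)-carboxylate F1. Heating F1 gives the menthyl ester aldehyde F2 (not isolated, both C3 epimers), which is cyclised with achiral [Rh(Ph2PCH2CH2PPh2)]ClO4 and equilibrated with DBU. The two diastereomeric cis-fused ketones are separated by chromatography or crystallisation to give (1R,2S,5R)-menthyl (4aS,7R,7aS)-4,7-dimethyl-6-oxo-1,4a,5,6,7,7a-hexahydro-2H-cyclopenta[c]pyridine-2-carboxylate F3. Hydrogenation (H2, Pd/C) gives the saturated menthyl carbamate F4, and LiAlH4 reduces its ketone and carbamate, which comes back to the route at 8.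

Step 2. Hydride addition at C2 of the acylpyridinium ion, next to the methyl group, may compete with addition at C6 and erode the regioselectivity. The fallback sets out from 3 and uses a sterically governed metal-catalysed 1,2-hydroboration: pinacolborane with [Rh(cod)Cl]2 and PCy3 should put hydrogen on the less hindered α-carbon and boron on nitrogen to give 5-methyl-4-{[(1E)-prop-1-en-1-yloxy]methyl}-1-(4,4,5,5-tetramethyl-1,3,2-dioxaborolan-2-yl)-1,2-dihydropyridine F5. Exchange of the N–B bond with methyl chloroformate comes back to the route at 4.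

Step 9. The second inversion may stall or the activated secondary alcohol may eliminate, leaving mono-ester and alkene. The fallback sets out from 8 and separates inversion from ester formation. Mitsunobu reaction with 4-nitrobenzoic acid gives (4S,4aR,6S,7R,7aS)-2,4,7-trimethyloctahydro-1H-cyclopenta[c]pyridin-6-yl 4-nitrobenzoate F6, and methanolysis (K2CO3, MeOH) gives (4S,4aR,6S,7R,7aS)-2,4,7-trimethyloctahydro-1H-cyclopenta[c]pyridin-6-ol F7. F7 (2.2 equiv) is acylated with 13 (EDC·HCl, DMAP, CH2Cl2) with retention, which comes back to the route at 14.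

Further compounds
F1 | step 3 | (1R,2S,5R)-menthyl 5-methyl-4-{[(1E)-prop-1-en-1-yloxy]methyl}pyridine-1(2H)-carboxylate | C[C@@H]1CC[C@H]([C@@H](C1)OC(=O)N2CC=C(CO/C=C/C)C(C)=C2)C(C)C
F2 | step 3 | (1R,2S,5R)-menthyl 5-methyl-4-methylidene-3-(1-oxopropan-2-yl)-3,4-dihydropyridine-1(2H)-carboxylate (3R epimer drawn) | C[C@@H]1CC[C@H]([C@@H](C1)OC(=O)N2C[C@H](C(C)C=O)C(=C)C(C)=C2)C(C)C
F3 | step 3 | (1R,2S,5R)-menthyl (4aS,7R,7aS)-4,7-dimethyl-6-oxo-1,4a,5,6,7,7a-hexahydro-2H-cyclopenta[c]pyridine-2-carboxylate | O=C1C[C@H]2[C@H](CN(C(=O)O[C@@H]3C[C@H](C)CC[C@H]3C(C)C)C=C2C)[C@H]1C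
F4 | step 3 | (1R,2S,5R)-menthyl (4S,4aR,7R,7aS)-4,7-dimethyl-6-oxooctahydro-2H-cyclopenta[c]pyridine-2-carboxylate | O=C1C[C@H]2[C@H](CN(C(=O)O[C@@H]3C[C@H](C)CC[C@H]3C(C)C)C[C@H]2C)[C@H]1C
F5 | step 2 | 5-methyl-4-{[(1E)-prop-1-en-1-yloxy]methyl}-1-(4,4,5,5-tetramethyl-1,3,2-dioxaborolan-2-yl)-1,2-dihydropyridine | CC1(C)OB(OC1(C)C)N2CC=C(CO/C=C/C)C(C)=C2
F6 | step 9 | (4S,4aR,6S,7R,7aS)-2,4,7-trimethyloctahydro-1H-cyclopenta[c]pyridin-6-yl 4-nitrobenzoate | O=C(O[C@H]1C[C@H]2[C@H](CN(C)C[C@H]2C)[C@H]1C)c3ccc(cc3)[N+](=O)[O-]
F7 | step 9 | (4S,4aR,6S,7R,7aS)-2,4,7-trimethyloctahydro-1H-cyclopenta[c]pyridin-6-ol | O[C@H]1C[C@H]2[C@H](CN(C)C[C@H]2C)[C@H]1C
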